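**Retrosynthetic overview**
1. Last bond made: the depside ester C–O, by acylating the ring B phenol (a 4-hydroxy-2-methoxy-3,6-dimethylbenzoate) with a 2,4-di-O-benzyl ring A acid; the two benzyl ethers come off last.
2. Ring A acid: from an orsellinate ester by C3 formylation, O-benzylation and ester hydrolysis under acetal cover. Ring B phenol: from a β-orcinolcarboxylate ester by 4-O-benzylation, 2-O-methylation and debenzylation.
3. Each resorcylate ester: from a 2,4-dioxocyclohexane-1-carboxylate by bromination–dehydrobromination.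
4. Key C–C bond: intermolecular Michael addition of a β-keto ester to a crotonate ester, followed in the same pot by Dieckmann (Claisen) ring closure.
5. Ring order: the ring B carbocycle first (steps 1–2), then the ring A carbocycle (steps 6–7); no other ring is made.

Assumption: the target has no stereocentre, so it is made as the single achiral compound drawn; the non-aromatic Michael and dione intermediates carry epimerisable stereocentres, are used as stereoisomer mixtures and are written without stereodescriptors.

**Route**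

Step 1
Reactants: 1 methyl 3-oxopentanoate; 2 methyl (E)-but-2-enoate
Product: 4 methyl 3,6-dimethyl-2,4-dioxocyclohexane-1-carboxylate, via Michael adduct 3 (not isolated)
Conditions: NaOMe (1.1 equiv), MeOH, reflux, 16 h; then aq. HCl
Reagents that add atoms: none
Why: Michael addition of the β-keto ester C2 carbanion to the crotonate β-carbon joins the two fragments, and Dieckmann (intramolecular Claisen) attack of the ethyl-ketone enolate on the remote ester closes the six-membered ring, driven by the stable β-diketone enolate; the three stereocentres are epimerisable and vanish in step 2.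

Step 2
Reactants: 4 methyl 3,6-dimethyl-2,4-dioxocyclohexane-1-carboxylate
Product: 7 methyl 2,4-dihydroxy-3,6-dimethylbenzoate, via 3-bromo dione 5 (not isolated), via 5-bromo dione 6 (not isolated)
Conditions: Br2 (1.0 equiv), DMF, 0 °C to rt, then 80 °C
Reagents that add atoms: none
Why: Bromination–dehydrobromination aromatisation: bromine first attacks C3 of the enolised β-diketone, HBr moves it to C5, and E2 loss of HBr in warm DMF followed by enolisation gives the resorcinol, erasing all stereocentres.

Step 3
Reactants: 7 methyl 2,4-dihydroxy-3,6-dimethylbenzoate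
Product: 8 methyl 4-(benzyloxy)-2-hydroxy-3,6-dimethylbenzoate
Conditions: BnBr (1.05 equiv), K2CO3, acetone, reflux
Reagents that add atoms: benzyl bromide, BrCc1ccccc1
Why: Williamson etherification is selective for the 4-OH because the 2-OH is locked in a hydrogen bond to the ester carbonyl and is much less acidic under K2CO3 in acetone.

Step 4
Reactants: 8 methyl 4-(benzyloxy)-2-hydroxy-3,6-dimethylbenzoate
Product: 9 methyl 4-(benzyloxy)-2-methoxy-3,6-dimethylbenzoate
Conditions: MeI (3 equiv), K2CO3, DMF, 50 °C
Reagents that add atoms: iodomethane, CI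
Why: With the 4-OH masked, a forcing Williamson methylation in DMF alkylates the chelated, hindered 2-OH, the only nucleophile left.

Step 5
Reactants: 9 methyl 4-(benzyloxy)-2-methoxy-3,6-dimethylbenzoate
Product: 10 methyl 4-hydroxy-2-methoxy-3,6-dimethylbenzoate
Conditions: H2 (1 atm), 10% Pd/C, EtOAc, rt
Reagents that add atoms: none
Why: Catalytic hydrogenolysis of the aryl benzyl ether is fast and leaves the methyl ester, the methyl ether and the arene untouched.

Step 6
Reactants: 11 methyl acetoacetate; 2 methyl (E)-but-2-enoate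
Product: 13 methyl 6-methyl-2,4-dioxocyclohexane-1-carboxylate, via Michael adduct 12 (not isolated)
Conditions: NaOMe (1.1 equiv), MeOH, reflux, 16 h; then aq. HCl
Reagents that add atoms: none
Why: The same Michael addition/Dieckmann condensation as in step 1, here with the acetyl methyl enolate closing the ring; the two stereocentres vanish in step 7.

Step 7
Reactants: 13 methyl 6-methyl-2,4-dioxocyclohexane-1-carboxylate
Product: 16 methyl 2,4-dihydroxy-6-methylbenzoate, via 3-bromo dione 14 (not isolated), via 5-bromo dione 15 (not isolated)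
Conditions: Br2 (1.0 equiv), DMF, 0 °C to rt, then 80 °C
Reagents that add atoms: none
Why: Bromination–dehydrobromination aromatisation as in step 2; one equivalent of bromine in DMF is consumed by the far more nucleophilic dione enol, so the resorcinol ring is not brominated.

Step 8
Reactants: 16 methyl 2,4-dihydroxy-6-methylbenzoate
Product: 18 methyl 3-formyl-2,4-dihydroxy-6-methylbenzoate, via chloro ether 17 (not isolated)
Conditions: Cl2CHOMe (1.5 equiv), TiCl4 (3 equiv), CH2Cl2, 0 °C; then ice/1 M HCl
Reagents that add atoms: dichloromethyl methyl ether, COC(Cl)Cl; water, O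
Why: Rieche formylation: the titanium chelate of the 2-O/ester unit and the titanium 4-phenoxide both deliver the chloro(methoxy)methyl cation to C3, the carbon ortho to both oxygens, whereas C5 is ortho to only one oxygen and flanked by the 6-methyl; aqueous acid then hydrolyses the chloro ether to the aldehyde.

Step 9
Reactants: 18 methyl 3-formyl-2,4-dihydroxy-6-methylbenzoate
Product: 20 methyl 2,4-bis(benzyloxy)-3-formyl-6-methylbenzoate, via monobenzyl ether 19 (not isolated)
Conditions: BnBr (2.5 equiv), K2CO3 (3 equiv), DMF, 60 °C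
Reagents that add atoms: benzyl bromide, BrCc1ccccc1
Why: Double Williamson benzylation in DMF, the less hindered 4-OH reacting first and the 2-OH between ester and aldehyde following on heating; C-alkylation is not an issue because C3 is substituted.

Step 10
Reactants: 20 methyl 2,4-bis(benzyloxy)-3-formyl-6-methylbenzoate
Product: 21 methyl 2,4-bis(benzyloxy)-3-(1,3-dioxolan-2-yl)-6-methylbenzoate
Conditions: HOCH2CH2OH (5 equiv), p-TsOH (cat.), PhMe, Dean–Stark, reflux
Reagents that add atoms: ethylene glycol, OCCO
Why: Acid-catalysed acetalisation with azeotropic removal of water masks the aldehyde as a base-stable 1,3-dioxolane before the hydroxide step, and benzyl ethers and the hindered ester are inert to catalytic acid.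

Step 11
Reactants: 21 methyl 2,4-bis(benzyloxy)-3-(1,3-dioxolan-2-yl)-6-methylbenzoate
Product: 23 2,4-bis(benzyloxy)-3-formyl-6-methylbenzoic acid, via dioxolane acid 22 (not isolated)
Conditions: KOH (5 equiv), DMSO–H2O (4:1), 90 °C; then 2 M HCl, THF–H2O, rt
Reagents that add atoms: potassium hydroxide, [K+].[OH-]; water, O
Why: Hot KOH in aqueous DMSO saponifies the doubly ortho-substituted methyl ester (BAc2) while the acetal keeps hydroxide off the formyl carbon (no Cannizzaro reaction or deformylation), and the acidic work-up frees the acid and hydrolyses the electron-rich acetal.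

Step 12
Reactants: 23 2,4-bis(benzyloxy)-3-formyl-6-methylbenzoic acid; 10 methyl 4-hydroxy-2-methoxy-3,6-dimethylbenzoate
Product: 25 methyl 4-{[2,4-bis(benzyloxy)-3-formyl-6-methylbenzoyl]oxy}-2-methoxy-3,6-dimethylbenzoate, via mixed anhydride 24 (not isolated)
Conditions: (CF3CO)2O (4 equiv), PhMe, rt
Reagents that add atoms: none
Why: Mixed-anhydride esterification: trifluoroacetic anhydride turns the hindered, electron-rich acid into an acylium-like donor that O-acylates the single free phenol of 10, and the benzyl ethers rule out self-condensation of the acid.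

Step 13
Reactants: 25 methyl 4-{[2,4-bis(benzyloxy)-3-formyl-6-methylbenzoyl]oxy}-2-methoxy-3,6-dimethylbenzoate
Product: 27 methyl 4-[(3-formyl-2,4-dihydroxy-6-methylbenzoyl)oxy]-2-methoxy-3,6-dimethylbenzoate, via monobenzyl depside 26 (not isolated)
Conditions: H2 (1 atm), 10% Pd/C, EtOAc, rt, stopped after 2 equiv H2
Reagents that add atoms: none
Why: Hydrogenolysis of aryl benzyl ethers over Pd/C in ethyl acetate is much faster than reduction of the aldehyde, which becomes chelated to the freed ortho hydroxyls; no alcohol solvent is used because the depside ester is prone to alcoholysis.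

**Compound list**

1 | methyl 3-oxopentanoate | CCC(=O)CC(=O)OC | starting material
2 | methyl (E)-but-2-enoate (methyl crotonate) | C/C=C/C(=O)OC | starting material
3 | dimethyl 3-methyl-2-propanoylpentanedioate (Michael adduct, stereoisomer mixture, formed in the flask) | CCC(=O)C(C(=O)OC)C(C)CC(=O)OC | intermediate
4 | methyl 3,6-dimethyl-2,4-dioxocyclohexane-1-carboxylate (stereoisomer mixture) | COC(=O)C1C(C)CC(=O)C(C)C1=O | intermediate
5 | methyl 3-bromo-3,6-dimethyl-2,4-dioxocyclohexane-1-carboxylate (stereoisomer mixture, formed in the flask) | COC(=O)C1C(C)CC(=O)C(C)(Br)C1=O | intermediate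
6 | methyl 5-bromo-3,6-dimethyl-2,4-dioxocyclohexane-1-carboxylate (stereoisomer mixture, formed in the flask) | COC(=O)C1C(C)C(Br)C(=O)C(C)C1=O | intermediate
7 | methyl 2,4-dihydroxy-3,6-dimethylbenzoate (methyl β-orcinolcarboxylate) | COC(=O)c1c(C)cc(O)c(C)c1O | intermediate
8 | methyl 4-(benzyloxy)-2-hydroxy-3,6-dimethylbenzoate | COC(=O)c1c(C)cc(OCc2ccccc2)c(C)c1O | intermediate
9 | methyl 4-(benzyloxy)-2-methoxy-3,6-dimethylbenzoate | COC(=O)c1c(C)cc(OCc2ccccc2)c(C)c1OC | intermediate
10 | methyl 4-hydroxy-2-methoxy-3,6-dimethylbenzoate | COC(=O)c1c(C)cc(O)c(C)c1OC | intermediate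
11 | methyl acetoacetate (methyl 3-oxobutanoate) | CC(=O)CC(=O)OC | starting material
12 | dimethyl 2-acetyl-3-methylpentanedioate (Michael adduct, stereoisomer mixture, formed in the flask) | CC(=O)C(C(=O)OC)C(C)CC(=O)OC | intermediate
13 | methyl 6-methyl-2,4-dioxocyclohexane-1-carboxylate (stereoisomer mixture) | COC(=O)C1C(C)CC(=O)CC1=O | intermediate
14 | methyl 3-bromo-6-methyl-2,4-dioxocyclohexane-1-carboxylate (stereoisomer mixture, formed in the flask) | COC(=O)C1C(C)CC(=O)C(Br)C1=O | intermediate
15 | methyl 5-bromo-6-methyl-2,4-dioxocyclohexane-1-carboxylate (stereoisomer mixture, formed in the flask) | COC(=O)C1C(C)C(Br)C(=O)CC1=O | intermediate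
16 | methyl 2,4-dihydroxy-6-methylbenzoate (methyl orsellinate) | COC(=O)c1c(C)cc(O)cc1O | intermediate
17 | methyl 3-[chloro(methoxy)methyl]-2,4-dihydroxy-6-methylbenzoate (formed in the flask) | COC(Cl)c1c(O)cc(C)c(C(=O)OC)c1O | intermediate
18 | methyl 3-formyl-2,4-dihydroxy-6-methylbenzoate (methyl haematommate) | COC(=O)c1c(C)cc(O)c(C=O)c1O | intermediate
19 | methyl 4-(benzyloxy)-3-formyl-2-hydroxy-6-methylbenzoate (formed in the flask) | COC(=O)c1c(C)cc(OCc2ccccc2)c(C=O)c1O | intermediate
20 | methyl 2,4-bis(benzyloxy)-3-formyl-6-methylbenzoate | COC(=O)c1c(C)cc(OCc2ccccc2)c(C=O)c1OCc1ccccc1 | intermediate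
21 | methyl 2,4-bis(benzyloxy)-3-(1,3-dioxolan-2-yl)-6-methylbenzoate | COC(=O)c1c(C)cc(OCc2ccccc2)c(C2OCCO2)c1OCc1ccccc1 | intermediate
22 | 2,4-bis(benzyloxy)-3-(1,3-dioxolan-2-yl)-6-methylbenzoic acid (formed in the flask, first as its potassium salt) | OC(=O)c1c(C)cc(OCc2ccccc2)c(C2OCCO2)c1OCc1ccccc1 | intermediate
23 | 2,4-bis(benzyloxy)-3-formyl-6-methylbenzoic acid | OC(=O)c1c(C)cc(OCc2ccccc2)c(C=O)c1OCc1ccccc1 | intermediate
24 | 2,4-bis(benzyloxy)-3-formyl-6-methylbenzoic trifluoroacetic anhydride (formed in the flask) | O=C(OC(=O)C(F)(F)F)c1c(C)cc(OCc2ccccc2)c(C=O)c1OCc1ccccc1 | intermediate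
25 | methyl 4-{[2,4-bis(benzyloxy)-3-formyl-6-methylbenzoyl]oxy}-2-methoxy-3,6-dimethylbenzoate | COC(=O)c1c(C)cc(OC(=O)c2c(C)cc(OCc3ccccc3)c(C=O)c2OCc2ccccc2)c(C)c1OC | intermediate
26 | methyl 4-{[2-(benzyloxy)-3-formyl-4-hydroxy-6-methylbenzoyl]oxy}-2-methoxy-3,6-dimethylbenzoate (formed in the flask) | COC(=O)c1c(C)cc(OC(=O)c2c(C)cc(O)c(C=O)c2OCc2ccccc2)c(C)c1OC | intermediate
27 | methyl 4-[(3-formyl-2,4-dihydroxy-6-methylbenzoyl)oxy]-2-methoxy-3,6-dimethylbenzoate (2'-O-methylatranorin) | COC(=O)c1c(C)cc(OC(=O)c2c(C)cc(O)c(C=O)c2O)c(C)c1OC | target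

**Step count and risks**

Total: 13 steps. Longest linear sequence: 8 steps (steps 6–13, from 11 and 2 to 27); the ring B branch (steps 1–5) joins at step 12.

The three steps most likely to fail:

Step 2 (one-pot aromatisation of the 3-methyl dione). The first-formed C3 bromide is tertiary and must transpose before HBr can be lost, so the reaction may stall or give mixtures. Fallback: set out again from 4 and over-brominate on purpose with Br2 (2.1 equiv) in AcOH at room temperature, where HBr moves the bromine and the excess caps the only free ring position, to give crystalline methyl 5-bromo-2,4-dihydroxy-3,6-dimethylbenzoate F1. Hydrogenolysis of the C–Br bond (H2, 10% Pd/C, NaOAc, MeOH) then comes back to the route at 7.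

Step 8 (regiochemistry of the formylation). The C5 aldehyde may form alongside the C3 aldehyde and be hard to remove. Fallback: block C5 first. From 16, NBS (1.0 equiv, MeCN, 0 °C) brominates para to the chelated 2-OH and gives methyl 5-bromo-2,4-dihydroxy-6-methylbenzoate F2. The same Cl2CHOMe/TiCl4 formylation can then only reach C3 and gives methyl 5-bromo-3-formyl-2,4-dihydroxy-6-methylbenzoate F3. Hydrodebromination (H2, 10% Pd/C, NaOAc, MeOH, stopped at one equivalent) comes back to the route at 18.

Step 13 (debenzylation next to the aldehyde). Over-reduction of the formyl group to hydroxymethyl or methyl would be fatal at the last step. Fallback: remove the benzyl groups before the aldehyde exists. From 16, BnBr/K2CO3/DMF gives methyl 2,4-bis(benzyloxy)-6-methylbenzoate F4, and KOH in aqueous DMSO gives 2,4-bis(benzyloxy)-6-methylbenzoic acid F5. Trifluoroacetic anhydride in toluene with phenol 10 gives methyl 4-{[2,4-bis(benzyloxy)-6-methylbenzoyl]oxy}-2-methoxy-3,6-dimethylbenzoate F6, and hydrogenolysis (H2, 10% Pd/C, EtOAc) gives methyl 4-[(2,4-dihydroxy-6-methylbenzoyl)oxy]-2-methoxy-3,6-dimethylbenzoate F7. Formylation of F7 (Cl2CHOMe, TiCl4, CH2Cl2, 0 °C), directed to C3 of ring A by the same chelation as in step 8, comes back to the route at 27.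

Further compounds
F1 | step 2 | methyl 5-bromo-2,4-dihydroxy-3,6-dimethylbenzoate | COC(=O)c1c(C)c(Br)c(O)c(C)c1O
F2 | step 8 | methyl 5-bromo-2,4-dihydroxy-6-methylbenzoate | COC(=O)c1c(C)c(Br)c(O)cc1O
F3 | step 8 | methyl 5-bromo-3-formyl-2,4-dihydroxy-6-methylbenzoate | COC(=O)c1c(C)c(Br)c(O)c(C=O)c1O
F4 | step 13 | methyl 2,4-bis(benzyloxy)-6-methylbenzoate | COC(=O)c1c(C)cc(OCc2ccccc2)cc1OCc1ccccc1
F5 | step 13 | 2,4-bis(benzyloxy)-6-methylbenzoic acid | OC(=O)c1c(C)cc(OCc2ccccc2)cc1OCc1ccccc1
F6 | step 13 | methyl 4-{[2,4-bis(benzyloxy)-6-methylbenzoyl]oxy}-2-methoxy-3,6-dimethylbenzoate | COC(=O)c1c(C)cc(OC(=O)c2c(C)cc(OCc3ccccc3)cc2OCc2ccccc2)c(C)c1OC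
F7 | step 13 | methyl 4-[(2,4-dihydroxy-6-methylbenzoyl)oxy]-2-methoxy-3,6-dimethylbenzoate | COC(=O)c1c(C)cc(OC(=O)c2c(C)cc(O)cc2O)c(C)c1OC
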